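**Two amounts.** Start from 43.9: the alpha run took that many times the charge of the epsilon run.

| setting | epsilon | alpha | grey | ochre | teal | red |
|---|---|---|---|---|---|---|
| D | 0.041 mM | 1.8 mM | 0.060 mM | 0.20 mM | 0.60 mM | 2.0 mM |
| remark | run made earlier | run made earlier |  |  |  |  |
| time |  |  | 2.5 min | 2.5 min | 2.5 min | 2.5 min |

| run | time / s | G / % | D / % |
|---|---|---|---|
| epsilon | 10.0 | 1.5 | 71.0 |
| epsilon | 15.0 | 2.4 | 64.9 |
| epsilon | 25.0 | 3.1 | 57.4 |
| epsilon | 40.0 | 4.7 | 50.3 |
| epsilon | 60.0 | 5.9 | 44.8 |
| epsilon | 120 | 9.9 | 32.6 |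
| alpha | 20.0 | 2.3 | 60.5 |
| alpha | 40.0 | 4.5 | 50.6 |
| alpha | 50.0 | 5.3 | 47.1 |
| alpha | 80.0 | 7.5 | 40.0 |
| alpha | 120 | 9.7 | 33.8 |

(standard deviation of a reading: 0.3 percentage points)

- "hardly changes" means that all values lie within two and a half points (for a concentration: within two and a half percent of the largest)

- [G] at the end for grey, ochre, teal, red, in this order
- the shape of the row from first to last (rises all the way / rises, then falls / falls, then rises / hardly changes / falls all the way)

**Go logarithmic.** Take cG at 120 s in both runs: 0.00406 mM in epsilon, 0.175 mM in alpha. Divide the logarithm of their ratio by the logarithm of the charge ratio. That gives a reading of 0.995, the charge exponent: powers of ten gained in cG per power of ten gained in charge. An exponent of one means first-order behaviour, with the percentage at a fixed time independent of the charge. The two percentages differ by 0.2 percentage points, less than the scatter of 0.3 points.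

**My reckoning.** Apply the exponent from grey to red: cG should grow by a factor of 32.7.

**The forecast.** It gives 0.0068 mM, 0.0228 mM, 0.068 mM and 0.228 mM, a row that rises all the way, on the ground that “percent yield at a fixed time should not depend on charge”. From grey to red its row grows by a factor of 33.5, where mine gives 32.7.

**The result.** The flasks give 0.00690 mM, 0.0230 mM, 0.0690 mM and 0.230 mM, a row that rises all the way.

    D ⇌ Z (K = 0.240, k = 0.00835 s⁻¹)
    D → G (k = 0.00170 s⁻¹)
    D ⇌ L (K = 0.170, k = 0.0322 s⁻¹)
    Z → E (k = 0.0268 s⁻¹)
    L ⇌ X (K = 13.3, k = 0.0180 s⁻¹)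
    D ⇌ Q (K = 0.346, k = 0.0155 s⁻¹)

**Exponent again.** Grey to red returns an exponent of 1.00, and ochre to teal returns 1.00, beside the reading of 0.995 from the earlier runs. In grey, half the turnover of D into L is done by 0.117 min, earlier than the 0.677 min for D into Z. At 2.50 min, grey holds G at 11.5% beside D at 28.9% and E at 22.7%.

Readings and results are simulated with made-up constants; the scatter is artificial.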